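**Plan**

1. Ring numbering: C1 = C(CH3)(CH=CHBr), C2 = CHBr, C3 = CH2, C4 = CHCl, C5 = C(CH3)Cl, C6 = CH2. The retrosynthesis cuts C2–Br and C4–Cl back to C–O bonds of opposite configuration, C5–Cl back to the C5–O bond of a C4–C5 epoxide, then the bromoalkene C=C (to a formyl group) and the C5–CH3 bond.
2. The last cut opens the ring at C1–C2 and C5–C6. C1 with its methyl group, its one-carbon arm and C6 is a methacrolein unit; C2–C5 with oxygen on C4, para to the quaternary carbon, is a 1-amino-3-siloxybutadiene.
3. Forward: the only ring closes in step 2. Then follow arm olefination, C5 methylation and dehydrogenation to a cross-conjugated dienone, C2 oxygenation, reductive transposition of the second enone to the C4=C5 alkene, epoxidation, and three C–O to C–halogen exchanges.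
4. Stereochemistry: C1 comes from the chiral hydrogen-bond catalyst of the cycloaddition. C2 comes from a chiral copper catalyst (oxygen anti to the bromovinyl group). C4 and C5 come from an epoxidation directed by the C2 hydroxyl. Bromide at C2 and chloride at C5 and C4 then enter with inversion, so all three halogens end cis to the bromovinyl group.

Key step: step 2

Remark: the sense of induction of the TADDOL-catalysed cycloaddition and of the copper–bisphosphine borylation is assumed to be selectable through the catalyst antipode; the assignments would be checked by correlation at 6 and by NOE at 11.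

**Route**

Step 1
Reactants: 1 (E)-4-(dimethylamino)but-3-en-2-one; 2 tert-butyl(chloro)dimethylsilane
Product: 3 (E)-1-(dimethylamino)-3-(tert-butyldimethylsilyloxy)buta-1,3-diene
Conditions: NaHMDS, THF, −78 °C; then TBSCl, −78 °C → rt
Reagents that add atoms: tert-butyl(chloro)dimethylsilane (2), CC(C)(C)[Si](C)(C)Cl
Why: Enolate silylation: kinetic deprotonation of the methyl ketone of the vinylogous amide and O-silylation of the cross-conjugated enolate should give the diene with the E enamine geometry retained, no stereocentre being formed.

Step 2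
Reactants: 3 (E)-1-(dimethylamino)-3-(tert-butyldimethylsilyloxy)buta-1,3-diene; 4 methacrolein
Product: 6 (R)-4-formyl-4-methylcyclohex-2-en-1-one, via endo cycloadduct 5 (not isolated)
Conditions: 1-naphthyl-TADDOL (20 mol %, antipode giving the R centre), PhMe, −80 °C; then 0.1 M HCl, THF, 0 °C
Reagents that add atoms: none
Why: The electron-rich diene adds to the hydrogen-bonded aldehyde in a concerted but strongly asynchronous [4+2] cycloaddition, the free diene CH2 terminus (C5) bonding ahead to the acrolein CH2 (C6) while the amino-bearing terminus (C2) closes onto the α-carbon (C1); the closest known reaction type is the hydrogen-bond-catalysed Diels–Alder reaction of 1-amino-3-siloxydienes with α-substituted acroleins. The six-membered ring is closed in the [4+2] cycloaddition mode, both σ-bonds arising in one event. The quaternary centre C1 is controlled by the chiral diol, which binds the formyl oxygen through one hydroxyl and covers one enantioface with a naphthyl group; the C2 centre (endo, amino cis to formyl) is transient and is erased on work-up. The step needs enantiofacial and regiochemical control: the first rests on the catalyst, the second on the matched polarisation by the 1-amino and 3-siloxy donors, which places oxygen on C4. Dilute acid then hydrolyses the silyl enol ether and expels dimethylamine by β-elimination to give the enone, which is taken on crude because the vinylogous β-keto aldehyde is base-sensitive.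

Step 3
Reactants: 6 (R)-4-formyl-4-methylcyclohex-2-en-1-one
Product: 7 (R)-4-[(E)-2-bromoethenyl]-4-methylcyclohex-2-en-1-one
Conditions: CrBr2, CHBr3, THF, 0 °C → rt
Reagents that add atoms: bromoform, BrC(Br)Br
Why: Takai olefination: the gem-dichromium species from bromoform adds to the aldehyde much faster than to the ketone and anti-elimination of the β-oxido dichromium adduct should give the E bromoalkene, chromium(II) bromide being used so that no vinyl chloride arises by halide exchange; C1 is untouched.

Step 4
Reactants: 7 (R)-4-[(E)-2-bromoethenyl]-4-methylcyclohex-2-en-1-one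
Product: 8 (4R)-4-[(E)-2-bromoethenyl]-4,6-dimethylcyclohex-2-en-1-one (both C6 epimers)
Conditions: LDA, THF, −78 °C; then MeI, −78 → −30 °C
Reagents that add atoms: iodomethane, CI
Why: Kinetic α′-enolate alkylation: because C1 is quaternary, C5 carries the only enolisable hydrogens of the enone, so the methyl group is placed regiospecifically, and the new C5 centre is of no consequence since it becomes sp2 in the next step.

Step 5
Reactants: 8 (4R)-4-[(E)-2-bromoethenyl]-4,6-dimethylcyclohex-2-en-1-one
Product: 9 (S)-4-[(E)-2-bromoethenyl]-2,4-dimethylcyclohexa-2,5-dien-1-one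
Conditions: IBX, 4-methoxypyridine N-oxide, DMSO, rt → 50 °C
Reagents that add atoms: none
Why: IBX dehydrogenation of a ketone through its enol can only introduce unsaturation between C5 and C6, which gives a second, α-methyl-substituted enone for the later transposition and keeps C1 stereogenic because the two ring arms differ by the methyl group.

Step 6
Reactants: 9 (S)-4-[(E)-2-bromoethenyl]-2,4-dimethylcyclohexa-2,5-dien-1-one
Product: 11 (4S,5R)-4-[(E)-2-bromoethenyl]-5-hydroxy-2,4-dimethylcyclohex-2-en-1-one (hydroxyl trans to bromoethenyl), via boronic ester 10 (not isolated)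
Conditions: CuCl (5 mol %), NaOtBu (5 mol %), Josiphos SL-J001 (6 mol %, antipode fixed by screening), B2pin2 (1.05 equiv), MeOH, THF, 0 °C; then NaBO3·4H2O, THF–H2O, rt
Reagents that add atoms: bis(pinacolato)diboron, CC1(C)OB(OC1(C)C)B1OC(C)(C)C(C)(C)O1 (boron of 10 only); sodium perborate, [Na+].[O-]OB=O (hydroxyl oxygen of 11)
Why: Copper(I)-catalysed conjugate borylation followed by boron-to-oxygen oxidation with retention: the boryl copper should add only to the α-unsubstituted enone at C2, and the chiral bisphosphine is chosen so that boron enters on the face of the C1 methyl group, anti to the bromovinyl group (reagent control, since the two C1 substituents differ little in size), the minor diastereomer, which also carries the minor enantiomer from step 2, being removable at 11.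

Step 7
Reactants: 11 (4S,5R)-4-[(E)-2-bromoethenyl]-5-hydroxy-2,4-dimethylcyclohex-2-en-1-one
Product: 12 N′-[(4S,5R)-4-[(E)-2-bromoethenyl]-5-hydroxy-2,4-dimethylcyclohex-2-en-1-ylidene]-4-methylbenzenesulfonohydrazide
Conditions: TsNHNH2, MeOH, rt
Reagents that add atoms: p-toluenesulfonyl hydrazide, Cc1ccc(cc1)S(=O)(=O)NN
Why: Hydrazone formation from a 2-methylcyclohexenone in neutral methanol, where the β-hydroxyl is not eliminated and no stereocentre is touched.

Step 8
Reactants: 12 tosylhydrazone of 11
Product: 15 (1R,6S)-6-[(E)-2-bromoethenyl]-4,6-dimethylcyclohex-3-en-1-ol, via allylic tosylhydrazine 13 (not isolated), via allylic diazene 14 (not isolated)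
Conditions: catecholborane (2.5 equiv), CHCl3, 0 °C; then NaOAc·3H2O, 60 °C
Reagents that add atoms: none
Why: Kabalka-type reduction of an enone tosylhydrazone with alkene transposition: hydride adds to C4, loss of sulfinate gives the allylic diazene, and its retro-ene loss of dinitrogen delivers hydrogen to C6 and moves the double bond regiospecifically to C4=C5, leaving C1 and C2 unchanged.

Step 9
Reactants: 15 (1R,6S)-6-[(E)-2-bromoethenyl]-4,6-dimethylcyclohex-3-en-1-ol
Product: 16 (1S,3R,4S,6R)-4-[(E)-2-bromoethenyl]-4,6-dimethyl-7-oxabicyclo[4.1.0]heptan-3-ol (epoxide cis to hydroxyl, both trans to bromoethenyl)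
Conditions: VO(acac)2 (5 mol %), t-BuOOH, CH2Cl2, 0 °C → rt
Reagents that add atoms: tert-butyl hydroperoxide, CC(C)(C)OO
Why: Hydroxyl-directed vanadium-catalysed epoxidation of a cyclic homoallylic alcohol: the vanadium-bound C2 alkoxide should deliver oxygen to the face of the electron-rich C4=C5 bond cis to the hydroxyl, which sets C4 and C5, while the electron-poor bromoalkene is left alone.

Step 10
Reactants: 16 epoxy alcohol
Product: 17 (1R,3S,4S,6S)-4-bromo-3-[(E)-2-bromoethenyl]-1,3-dimethyl-7-oxabicyclo[4.1.0]heptane (ring bromine cis to bromoethenyl, epoxide trans to both)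
Conditions: CBr4, PPh3, 2,6-lutidine, PhMe, 0 → 50 °C
Reagents that add atoms: carbon tetrabromide, BrC(Br)(Br)Br
Why: Appel bromination with inversion: bromide displaces the axial oxyphosphonium group at C2 from the opposite face, as in known conversions of axial cyclohexanols next to a quaternary carbon into equatorial bromides, which puts bromine cis to the bromovinyl group, and the lutidine buffer keeps the epoxide from acid.

Step 11
Reactants: 17 bromo epoxide
Product: 18 (1S,2S,4S,5S)-5-bromo-4-[(E)-2-bromoethenyl]-2-chloro-2,4-dimethylcyclohexan-1-ol (hydroxyl trans to the tertiary chloride)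
Conditions: HCl (2 M in Et2O), CH2Cl2, −40 → 0 °C
Reagents that add atoms: hydrogen chloride, Cl
Why: Acid-mediated Markovnikov opening of a trisubstituted epoxide by chloride with inversion at the tertiary carbon (trans-diaxial opening) sets C5 with chlorine on the upper face and leaves the C4 hydroxyl on the lower face, the alternative diaxial opening at C4 being disfavoured because it would place bromine and chlorine syn-axial.

Step 12
Reactants: 18 trans-chlorohydrin
Product: 19 (1S,2S,4R,5S)-2-bromo-1-[(E)-2-bromoethenyl]-4,5-dichloro-1,5-dimethylcyclohexane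
Conditions: PPh3, NCS, PhMe, 0 → 60 °C
Reagents that add atoms: N-chlorosuccinimide, O=C1CCC(=O)N1Cl
Why: Appel-type deoxychlorination with inversion: chloride displaces the axial oxyphosphonium group at C4 from the upper face, as in known conversions of trans-β-chloro alcohols into cis-dichlorides, so that the secondary chloride ends equatorial and cis to the tertiary chloride.

**Compound list**

1 | (E)-4-(dimethylamino)but-3-en-2-one | CN(C)/C=C/C(C)=O | starting material
2 | tert-butyl(chloro)dimethylsilane | CC(C)(C)[Si](C)(C)Cl | starting material
3 | (E)-1-(dimethylamino)-3-(tert-butyldimethylsilyloxy)buta-1,3-diene | C=C(O[Si](C)(C)C(C)(C)C)/C=C/N(C)C | intermediate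
4 | methacrolein | C=C(C)C=O | starting material
5 | (1R,2S)-2-(dimethylamino)-1-methyl-4-(tert-butyldimethylsilyloxy)cyclohex-3-ene-1-carbaldehyde (amino cis to formyl) | O=C[C@]1(C)CCC(O[Si](C)(C)C(C)(C)C)=C[C@@H]1N(C)C | intermediate (not isolated)
6 | (R)-4-formyl-4-methylcyclohex-2-en-1-one | O=C1C=C[C@](C)(C=O)CC1 | intermediate
7 | (R)-4-[(E)-2-bromoethenyl]-4-methylcyclohex-2-en-1-one | O=C1C=C[C@](C)(/C=C/Br)CC1 | intermediate
8 | (4R)-4-[(E)-2-bromoethenyl]-4,6-dimethylcyclohex-2-en-1-one (C6 epimers) | O=C1C=C[C@](C)(/C=C/Br)CC1C | intermediate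
9 | (S)-4-[(E)-2-bromoethenyl]-2,4-dimethylcyclohexa-2,5-dien-1-one | O=C1C=C[C@](C)(/C=C/Br)C=C1C | intermediate
10 | (4S,5R)-4-[(E)-2-bromoethenyl]-2,4-dimethyl-5-(4,4,5,5-tetramethyl-1,3,2-dioxaborolan-2-yl)cyclohex-2-en-1-one (boron trans to bromoethenyl) | O=C1C[C@@H](B2OC(C)(C)C(C)(C)O2)[C@](C)(/C=C/Br)C=C1C | intermediate (not isolated)
11 | (4S,5R)-4-[(E)-2-bromoethenyl]-5-hydroxy-2,4-dimethylcyclohex-2-en-1-one | O=C1C[C@@H](O)[C@](C)(/C=C/Br)C=C1C | intermediate
12 | tosylhydrazone of 11 | Cc1ccc(cc1)S(=O)(=O)NN=C1C[C@@H](O)[C@](C)(/C=C/Br)C=C1C | intermediate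
13 | allylic N′-tosylhydrazine from hydride addition to 12 (C4 epimers) | Cc1ccc(cc1)S(=O)(=O)NNC1C[C@@H](O)[C@](C)(/C=C/Br)C=C1C | intermediate (not isolated)
14 | allylic diazene (C4 epimers) | N=NC1C[C@@H](O)[C@](C)(/C=C/Br)C=C1C | intermediate (not isolated)
15 | (1R,6S)-6-[(E)-2-bromoethenyl]-4,6-dimethylcyclohex-3-en-1-ol | CC1=CC[C@@H](O)[C@](C)(/C=C/Br)C1 | intermediate
16 | (1S,3R,4S,6R)-4-[(E)-2-bromoethenyl]-4,6-dimethyl-7-oxabicyclo[4.1.0]heptan-3-ol | C[C@]12O[C@H]1C[C@@H](O)[C@](C)(/C=C/Br)C2 | intermediate
17 | (1R,3S,4S,6S)-4-bromo-3-[(E)-2-bromoethenyl]-1,3-dimethyl-7-oxabicyclo[4.1.0]heptane | C[C@]12O[C@H]1C[C@H](Br)[C@](C)(/C=C/Br)C2 | intermediate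
18 | (1S,2S,4S,5S)-5-bromo-4-[(E)-2-bromoethenyl]-2-chloro-2,4-dimethylcyclohexan-1-ol | C[C@]1(Cl)C[C@@](C)(/C=C/Br)[C@@H](Br)C[C@@H]1O | intermediate
19 | (1S,2S,4R,5S)-2-bromo-1-[(E)-2-bromoethenyl]-4,5-dichloro-1,5-dimethylcyclohexane | C[C@]1(Cl)C[C@@](C)(/C=C/Br)[C@@H](Br)C[C@H]1Cl | target

**Step count**

Total: 12 steps. Longest linear sequence: 12 steps (1 → 19).

**Steps most likely to fail**

Step 12. The oxyphosphonium group at C4 sits next to a fully substituted carbon and trans-diaxial to the tertiary C–Cl bond. Backside displacement may therefore be slow enough for chlorine participation (bridged chloronium, leading to retention or a 1,2-chlorine shift and the trans-dichloride) or loss of HCl to take over. The fallback sets out from 18 and avoids any backside attack at C4. Dess–Martin periodinane (CH2Cl2, NaHCO3) would give the α-chloro ketone F1, whose C5 centre cannot epimerise. NaBH4 (MeOH, −40 °C), with hydride entering axially on the lower face anti to the axial C–Cl bond, would give the cis-chlorohydrin F2 with an equatorial hydroxyl on the upper face. Thionyl chloride followed by catalytic TiCl4 (CH2Cl2, 0 °C) would then convert the chlorosulfite into the chloride with retention by front-side delivery, which comes back to the route at 19. Any 18 re-formed in the reduction is recycled.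

Step 10. Substitution at the neopentyl-type carbinol is slow, which leaves room for elimination, for participation of the bromovinyl π-bond, and for opening of the epoxide by bromide under the heating needed. The fallback sets out from 16 and postpones the bromination until no epoxide is present. Acetylation (Ac2O, DMAP, pyridine) would give the epoxy acetate F3. Hydrogen chloride as in step 11 would give the chlorohydrin acetate F4, and PPh3–NCS as in step 12 the dichloro acetate F5. DIBAL-H (CH2Cl2, −78 °C) would free the dichloro alcohol F6, and CBr4–PPh3 (PhMe, 50 °C) would brominate it with inversion, returning to the route at 19.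

Step 6. The copper catalyst may discriminate poorly between the two faces at C2, since methyl and bromovinyl on C1 are of similar size, and the boryl copper may also attack the second enone or the vinyl bromide. The fallback sets out from 9 and moves the facial control to an iminium-catalysed epoxidation. A 9-amino-9-deoxy-epi-cinchona alkaloid salt (10 mol %) with aqueous H2O2 in dioxane would epoxidise only the α-unsubstituted enone and give the epoxy enone F7 with oxygen on the face of the C1 methyl group. SmI2 (THF–MeOH, −78 °C) would cleave the Cα–O bond reductively and return to the route at 11.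

Further compounds
F1 | step 12 | (2S,4S,5S)-5-bromo-4-[(E)-2-bromoethenyl]-2-chloro-2,4-dimethylcyclohexan-1-one | C[C@]1(Cl)C[C@@](C)(/C=C/Br)[C@@H](Br)CC1=O
F2 | step 12 | (1R,2S,4S,5S)-5-bromo-4-[(E)-2-bromoethenyl]-2-chloro-2,4-dimethylcyclohexan-1-ol (hydroxyl cis to the tertiary chloride) | C[C@]1(Cl)C[C@@](C)(/C=C/Br)[C@@H](Br)C[C@H]1O
F3 | step 10 | acetate of 16 | C[C@]12O[C@H]1C[C@@H](OC(C)=O)[C@](C)(/C=C/Br)C2
F4 | step 10 | chlorohydrin acetate (C2 acetate and C4 hydroxyl cis, tertiary chloride trans to both) | C[C@]1(Cl)C[C@@](C)(/C=C/Br)[C@H](OC(C)=O)C[C@@H]1O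
F5 | step 10 | cis-4,5-dichloro acetate | C[C@]1(Cl)C[C@@](C)(/C=C/Br)[C@H](OC(C)=O)C[C@H]1Cl
F6 | step 10 | cis-4,5-dichloro alcohol (C2 hydroxyl trans to bromoethenyl) | C[C@]1(Cl)C[C@@](C)(/C=C/Br)[C@H](O)C[C@H]1Cl
F7 | step 6 | 5,6-epoxide of 9 (oxygen trans to bromoethenyl) | O=C1C(C)=C[C@@](C)(/C=C/Br)[C@@H]2O[C@H]12
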